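## Structural features

The target is a tertiary alkyl aryl ether between C2 of a trans-decalin (ring A: C1–C4, C4a, C8a; ring B: C4a, C5–C8, C8a) and the 2-oxygen of a honokiol-type biaryl. Arene a carries the ether oxygen, with arene b ortho and an allyl group para to it; arene b is a 3-allyl-4-hydroxyphenyl group. All four stereocentres lie on the decalin: C4a (S, angular methyl) and C8a (S, hydrogen) are adjacent and trans, while C2 (R, methyl equatorial, aryloxy axial and anti to the angular methyl) and C7 (R, 2-hydroxypropan-2-yl equatorial and cis to the angular methyl) are each 1,3 to C8a and 1,4 to C4a. The fragile groups are the tertiary ether (ionised by protic and Lewis acids, able to lose the phenol by elimination), the tertiary alcohol (dehydration), the two allyl groups (reduced by any hydrogenation, moved into conjugation by metal hydrides or strong base) and the free phenol. The real difficulty is twofold: the hindered C2–O–aryl bond, best made by SNAr of a tertiary alkoxide so that the C–O bond at the stereocentre is never broken, and the relation of the quaternary C2 to the remote centres C4a, C8a and C7. The key step exploits ring B: with a C5=C6 double bond it is a cyclohexene whose C4a–C8a and C7–C8 bonds are the two σ-bonds of a [4+2] cycloaddition between a C4a=C5–C6=C7 diene and a C8a=C8 alkene. The four atoms C4–C3–C2–C1 of ring A then form the tether of a 1,7,9-decatriene, so that C2 with its methyl and aryloxy groups is the only stereocentre of the open chain and has to control the other three. C7 carries a carbinol that can come from an ester, which polarises the diene and, being enolisable, lets C7 be corrected after the cycloaddition.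

## Logic of the disconnections

**24 ⇒ 21 + 23 (23 ⇒ 22).** The biaryl bond a1–b1 is cut last. Arene b then arrives complete, with its allyl group and free hydroxyl, so neither a Claisen rearrangement nor a phenol protecting group is needed on material that carries the tertiary ether. The forward step must couple at a bromide flanked by a bulky tertiary alkoxy group without moving either allyl double bond. 23 comes from 22 by exchange of C–Br for C–B.

**21 ⇒ 20 ⇒ 19.** The allyl group of arene a is cut between the benzylic and the vinylic carbon, and the benzylic bromide is traced to the benzylic alcohol. The benzylic carbon is the former formyl carbon that activates the ether-forming substitution, so it serves twice. The allyl group has to be made after the hydrogenation of ring B, and the sp3–sp2 coupling must leave the aryl bromide alone.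

**19 ⇒ 17 (through 18).** Both C–CH3 bonds of the carbinol are cut, giving an ester at C7. The gain is an enolisable centre at C7. The forward step is a double Grignard addition that must not disturb the equatorial configuration.

**17 ⇒ 15 (through 16) ⇒ 14.** C7 is inverted back to its axial form, the benzylic pivalate is restored and the C5–C6 bond becomes a double bond. This exposes the cyclohexene of a cycloadduct. Forward, hydrogenation has to spare the aryl bromide, and epimerisation must follow hydrogenation so that the double bond cannot move into conjugation with the ester.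

**14 ⇒ 13.** The C4a–C8a and C7–C8 bonds are cut together. Both rings open, three stereocentres disappear and only C2 remains. The forward cycloaddition must give the trans ring fusion and the correct face relative to C2. It also needs a geometrically pure 2E,4E-diene, because a 4Z-isomer would cyclise to the wrong C4a/C7 relationship and most probably to a cis fusion.

**13 ⇒ 11 + 12.** The C3–C4 bond of the dienoate is cut. The C4=C5 geometry is then carried by a vinyl iodide and is not created in an olefination of a methyl ketone, which would give a mixture at that double bond. The forward coupling must react at the vinyl iodide and not at the aryl bromide.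

**11 ⇒ 10 ⇒ 9.** These are adjustments at the benzylic carbon: pivalate from alcohol, alcohol from aldehyde. The aldehyde is needed only for the substitution that follows in the retrosynthetic sense. It is reduced before the cycloaddition so that the phenoxide is a poorer leaving group at high temperature, and the ester protecting group is chosen so that a later step removes it without an operation of its own.

**9 ⇒ 6 + 7 (through 8).** The aryl C–O bond is cut. The tertiary alkoxide attacks an activated aryl fluoride, so the C–O bond of the stereocentre is untouched and the configuration is kept. The demand is a tertiary alkoxide that tolerates a vinyl iodide and an aldehyde partner.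

**6 ⇒ 4 (through 5).** The C–CH3 and C–I bonds on the former alkyne carbons are cut. Syn-carbometalation of a terminal alkyne fixes the E-geometry of the trisubstituted double bond. It is placed before the ether formation so that the Lewis-acidic aluminium reagent never meets the tertiary aryl ether.

**4 ⇒ 1 + 2 (through 3).** The bond between the carbinol carbon and the allyl group is cut. This is the only step in which a reagent sets absolute configuration; the catalyst has to distinguish a methyl group from an unbranched chain.

## Other disconnections considered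

**Alternative 1:** Ring B is cut at C4a–C5 and C8a–C8, so that ring A enters intact as the quinone A1 and ring B comes from the 2-substituted diene A2. In the forward direction a chiral Lewis acid bound to the vinylogous-ester carbonyl (C4) would make the methyl-bearing C4a=C8a bond the dienophile and give the cis-fused enedione A3. In its favour: the reaction is intermolecular and convergent and should run at low temperature. The catalyst sets the quaternary carbon C4a directly. The regiochemistry follows from the Lewis acid position, which puts the silyloxymethyl group on C7. Against it here: A3 is cis-fused and has the wrong oxidation pattern. C8a would have to be epimerised next to the C1 carbonyl, where an angular methyl makes the trans preference small. The C1 and C4 carbonyls would have to be removed and the C2 enol ether turned into the methyl carbinol. The tertiary ether would then be made by SNAr of an axial, ring-bound tertiary alkoxide. C7 would have to be oxidised, methylated twice and set by hydrogenation. Comparison: on mechanism Alternative 1 is the better plan, a Lewis-acid-promoted cycloaddition of matched partners against an unactivated thermal one near 200 °C. On absolute stereocontrol it is at least the equal, since the chosen plan depends on a methyl/alkyl differentiation in step 1. On structure the chosen plan is better: 13 already holds the tertiary aryl ether and the final oxidation level of ring A, and 14 is trans-fused as formed. On step economy the chosen plan is clearly shorter, because A3 needs a long series of redox and functional group changes.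

**Alternative 2:** Arene a is cut at a2–a3 and a1–a6: the 2-alkoxy-3-arylbutadiene A4 and methyl propiolate A5 would give the 1,4-cyclohexadiene A6. This would be dehydrogenated to the benzoate, whose ester carbon becomes the benzylic carbon of the allyl group. In its favour: an electron-rich diene and an activated alkyne are well matched. The crowded ortho-alkoxy biaryl is formed without SNAr and without a cross-coupling next to the bulky ether, and on these two points it is the better plan. Against it here: A4 already contains the whole decalin with all four stereocentres, so the disconnection leaves the stereochemical problem untouched. A4 is the enol ether of a tertiary alcohol, hard to make and labile to acid. Its aryl group opposes the directing effect of the alkoxy group, so regioisomers are to be expected. The isopropenyl group would still have to be hydrated before any allyl group is present. Comparison: on structure the two plans are complementary, not competing, because Alternative 2 builds the arene and the chosen plan the decalin. On mechanism the cycloaddition of Alternative 2 is the easier one. On step economy the ester-to-allyl sequence is the same as in the chosen route (equal), but the total is longer because a separate decalin synthesis must be added.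

**Alternative 3:** Arene b is cut at b1–b2 and b5–b6: the enamine of the arylacetaldehyde A7 would add to the dienone A8, and aldol condensation would close the cyclohexenone A9. Dehydrogenation (for example a Saegusa-type oxidation with Pd(OAc)2) and desilylation would then give the phenol. In its favour: both C–C bonds are made by mild polar chemistry. The allyl group of arene b arrives with A8. Both epimers at b1 converge on aromatisation. No cross-coupling at the hindered junction is needed, and on this last point it is the equal or the better of the chosen plan. Against it here: A7 presupposes the complete decalin ether and arene a. The aromatisation has to be carried out in the presence of two allyl groups and several benzylic and allylic C–H bonds. Arene b then costs three operations where the chosen plan needs two (steps 13 and 14). Comparison: on structure it offers nothing for the decalin. On mechanism it is mild but ends in an oxidation that is less selective than a Suzuki–Miyaura coupling. On step economy the chosen plan is shorter.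

Key step: step 7

**Remarks on the chemistry (before the steps)**

- Locants: all decalin compounds are numbered as in the target (C2 ether carbon, C4a angular-methyl carbon, C7 ester or carbinol carbon, C8a ring-fusion CH), even where a systematic name would number differently. Arene a is the ether-bearing ring and arene b the phenol ring.
- Assumption for step 1: the diol-catalysed allylboration known for aryl methyl ketones is taken to extend to the dialkyl ketone 1, with the face chosen by the catalyst enantiomer.
- Assumption on supply: 2 and 22 are taken as catalogue compounds.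
- Configuration check: the ether carbon is R in the open chain and stays R. The cycloadduct 14 is 2R,4aS,7R,8aS with the ester axial. 15 is 7S only because the CIP priorities change on hydrogenation. 17 is 7R with the ester equatorial, as in the target.

## Route

Step 1
Reactants: 1 hex-5-yn-2-one; 2 allyldiisopropoxyborane
Product: 4 (R)-4-methyloct-1-en-7-yn-4-ol, via borate ester 3 (not isolated)
Conditions: 3,3′-dibromo-1,1′-bi-2-naphthol (15 mol %; enantiomer that gives 4 with the required R configuration), PhMe/PhCF3 3:1, −35 °C; aq. work-up
Reagents that add atoms: none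
Why: Chiral-diol-catalysed asymmetric allylboration of a ketone: exchange of one isopropoxy group for the binaphthol gives a more Lewis-acidic allylboronate that adds through a closed six-membered chair transition state. The catalyst distinguishes methyl from the alkyl chain and delivers allyl to the Si face, which sets the carbinol carbon as R; the terminal alkyne is inert.

Step 2
Reactants: 4 (R)-4-methyloct-1-en-7-yn-4-ol
Product: 6 (4R,7E)-8-iodo-4,7-dimethylocta-1,7-dien-4-ol, via alkenylalane 5 (not isolated)
Conditions: Me3Al (3 equiv), Cp2ZrCl2 (0.3 equiv), CH2Cl2, 0 °C → rt; then I2, THF, −30 °C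
Reagents that add atoms: trimethylaluminium, C[Al](C)C; iodine, II
Why: Zirconium-catalysed methylalumination (Negishi carboalumination) adds CH3 and Al syn across the terminal alkyne with Al on the terminal carbon, and iodinolysis with retention gives the E-vinyl iodide. The alcohol is carried as its aluminium alkoxide and the monosubstituted alkene reacts far more slowly than the alkyne.

Step 3
Reactants: 6 (4R,7E)-8-iodo-4,7-dimethylocta-1,7-dien-4-ol; 7 3-bromo-4-fluorobenzaldehyde
Product: 9 3-bromo-4-{[(4R,7E)-8-iodo-4,7-dimethylocta-1,7-dien-4-yl]oxy}benzaldehyde, via potassium alkoxide 8 (not isolated)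
Conditions: KN(SiMe3)2 (1.05 equiv), THF, −40 °C; then 7, −40 °C → rt
Reagents that add atoms: none
Why: SNAr: the tertiary alkoxide attacks the fluorine-bearing carbon, activated by the para formyl and ortho bromo groups. The C–O bond of the stereocentre is not involved, so the R configuration is kept, and the vinyl iodide is inert to an alkoxide.

Step 4
Reactants: 9 3-bromo-4-{[(4R,7E)-8-iodo-4,7-dimethylocta-1,7-dien-4-yl]oxy}benzaldehyde
Product: 10 (3-bromo-4-{[(4R,7E)-8-iodo-4,7-dimethylocta-1,7-dien-4-yl]oxy}phenyl)methanol
Conditions: NaBH4, MeOH, 0 °C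
Reagents that add atoms: none
Why: Chemoselective hydride reduction of the aryl aldehyde. It is done before the cycloaddition so that the phenoxide is a poorer leaving group at 200 °C and the aryl bromide is less prone to oxidative addition in step 6.

Step 5
Reactants: 10 (3-bromo-4-{[(4R,7E)-8-iodo-4,7-dimethylocta-1,7-dien-4-yl]oxy}phenyl)methanol
Product: 11 3-bromo-4-{[(4R,7E)-8-iodo-4,7-dimethylocta-1,7-dien-4-yl]oxy}benzyl pivalate
Conditions: PivCl, pyridine, DMAP (cat.), CH2Cl2, 0 °C → rt
Reagents that add atoms: pivaloyl chloride, CC(C)(C)C(=O)Cl
Why: Acylation of the primary benzylic alcohol under basic conditions. The pivalate withstands the Heck reaction, 200 °C and hydrogenation, and is removed in step 9 in the same operation as the epimerisation.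

Step 6
Reactants: 11 3-bromo-4-{[(4R,7E)-8-iodo-4,7-dimethylocta-1,7-dien-4-yl]oxy}benzyl pivalate; 12 ethyl acrylate
Product: 13 ethyl (2E,4E,8R)-8-{2-bromo-4-[(pivaloyloxy)methyl]phenoxy}-5,8-dimethylundeca-2,4,10-trienoate
Conditions: 12 (5 equiv), Pd(OAc)2 (5 mol %), K2CO3, n-Bu4NCl, DMF, 25–40 °C
Reagents that add atoms: none
Why: Mizoroki–Heck reaction under ligand-free phase-transfer conditions: oxidative addition of the vinyl iodide to zerovalent palladium is much faster than that of the aryl bromide. Syn-insertion of the acrylate and syn-β-hydride elimination give the 2E double bond, and the 4E geometry of the iodide is retained.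

Step 7
Reactants: 13 ethyl (2E,4E,8R)-8-{2-bromo-4-[(pivaloyloxy)methyl]phenoxy}-5,8-dimethylundeca-2,4,10-trienoate
Product: 14 ethyl (2R,4aS,7R,8aS)-2-{2-bromo-4-[(pivaloyloxy)methyl]phenoxy}-2,4a-dimethyl-1,2,3,4,4a,7,8,8a-octahydronaphthalene-7-carboxylate (trans-fused; ester axial; target locants)
Conditions: PhMe (0.01 M, degassed), BHT (10 mol %), N,O-bis(trimethylsilyl)acetamide (0.2 equiv), silanised sealed tube, 200 °C
Reagents that add atoms: none
Why: Thermal intramolecular Diels–Alder reaction of a 1,7,9-decatriene: a concerted, suprafacial [4+2] cycloaddition in which the s-cis dienoate C4a=C5–C6=C7 adds to the monosubstituted alkene C8a=C8 and forms C4a–C8a and C7–C8. The closest known reaction type is the thermal cyclisation of 1,7,9-decatrienes whose tethered diene terminus carries a methyl group, which gives angularly methylated trans-octalins. Ring B is closed as the cyclohexene of the cycloaddition; ring A is closed by the four-atom tether as the C4a–C8a bond forms, the internal alkene carbon joining the tethered diene terminus so that the terminal CH2 stays outside ring A. C7 is fixed stereospecifically by the diene geometry: the ester is an outside (E) substituent and the methyl on C4a an inside (Z) substituent, so they end trans whatever the transition state (ester axial). C4a and C8a are set by the anti arrangement of the angular methyl and the dienophile hydrogen in a chair-like transition state, which gives the trans fusion; the inside methyl is expected to disfavour the syn, cis-fused arrangement. Their sense relative to C2 comes from the same chair, in which the C2 methyl (the larger group by conformational energy) is equatorial and the aryloxy group axial, placing oxygen anti to the angular methyl (4aS,8aS from 2R). The step needs trans-fusion and face selectivity; both rest on this chair and are expected to be moderate, so minor diastereomers would be removed by chromatography. The pure 2E,4E geometry from steps 2 and 6, the quaternary C2 (gem-dialkyl effect), the radical inhibitor, the acid scavenger and the exclusion of oxygen protect the substrate at 200 °C.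

Step 8
Reactants: 14 ethyl (2R,4aS,7R,8aS)-2-{2-bromo-4-[(pivaloyloxy)methyl]phenoxy}-2,4a-dimethyl-1,2,3,4,4a,7,8,8a-octahydronaphthalene-7-carboxylate
Product: 15 ethyl (2R,4aS,7S,8aS)-2-{2-bromo-4-[(pivaloyloxy)methyl]phenoxy}-2,4a-dimethyldecahydronaphthalene-7-carboxylate (ester axial)
Conditions: H2 (4 bar), RhCl(PPh3)3 (10 mol %), PhH/EtOH 1:1, 40 °C
Reagents that add atoms: none
Why: Homogeneous hydrogenation with RhCl(PPh3)3 reduces the cis-disubstituted ring alkene and leaves the aryl bromide, the benzylic pivalate and the ester untouched. No stereocentre is formed; the descriptor at C7 changes only through the CIP priorities.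

Step 9
Reactants: 15 ethyl (2R,4aS,7S,8aS)-2-{2-bromo-4-[(pivaloyloxy)methyl]phenoxy}-2,4a-dimethyldecahydronaphthalene-7-carboxylate
Product: 17 ethyl (2R,4aS,7R,8aS)-2-[2-bromo-4-(hydroxymethyl)phenoxy]-2,4a-dimethyldecahydronaphthalene-7-carboxylate (ester equatorial), via axial hydroxy ester 16 (not isolated)
Conditions: NaOEt (3 equiv), EtOH, reflux
Reagents that add atoms: none
Why: Ethoxide first transesterifies the pivalate (releasing the benzylic alcohol), then reversibly forms the ester enolate at C7. Reprotonation under thermodynamic control places the ester equatorial, cis to the angular methyl (7R); matching ethoxide to the ethyl ester avoids ester exchange. The axial epimer left at equilibrium would be separated and resubmitted.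

Step 10
Reactants: 17 ethyl (2R,4aS,7R,8aS)-2-[2-bromo-4-(hydroxymethyl)phenoxy]-2,4a-dimethyldecahydronaphthalene-7-carboxylate
Product: 19 2-[(2R,4aS,7R,8aS)-2-[2-bromo-4-(hydroxymethyl)phenoxy]-2,4a-dimethyldecahydronaphthalen-7-yl]propan-2-ol, via methyl ketone 18 (not isolated)
Conditions: MeMgBr (5 equiv), THF, 0 °C → rt; aq. NH4Cl
Reagents that add atoms: methylmagnesium bromide, C[Mg]Br
Why: Double Grignard addition to the ester through the methyl ketone gives the tertiary carbinol; one equivalent is consumed by the benzylic alcohol and the aryl bromide does not react. C7 keeps its equatorial configuration, which is also the favoured one if the ketone should enolise.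

Step 11
Reactants: 19 2-[(2R,4aS,7R,8aS)-2-[2-bromo-4-(hydroxymethyl)phenoxy]-2,4a-dimethyldecahydronaphthalen-7-yl]propan-2-ol
Product: 20 2-[(2R,4aS,7R,8aS)-2-[2-bromo-4-(bromomethyl)phenoxy]-2,4a-dimethyldecahydronaphthalen-7-yl]propan-2-ol
Conditions: CBr4, PPh3, 2,6-lutidine, CH2Cl2, 0 °C; used crude
Reagents that add atoms: carbon tetrabromide, BrC(Br)(Br)Br
Why: Appel reaction: the primary benzylic alcohol is activated as an alkoxyphosphonium ion and displaced by bromide under buffered, near-neutral conditions. The hindered tertiary alcohol and the acid-sensitive tertiary ether are not affected.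

Step 12
Reactants: 20 2-[(2R,4aS,7R,8aS)-2-[2-bromo-4-(bromomethyl)phenoxy]-2,4a-dimethyldecahydronaphthalen-7-yl]propan-2-ol
Product: 21 2-[(2R,4aS,7R,8aS)-2-(4-allyl-2-bromophenoxy)-2,4a-dimethyldecahydronaphthalen-7-yl]propan-2-ol
Conditions: CH2=CHMgBr (3 equiv), CuI (10 mol %), THF, −40 → 0 °C
Reagents that add atoms: vinylmagnesium bromide, C=C[Mg]Br
Why: Copper-catalysed cross-coupling of a benzylic bromide with a vinyl Grignard reagent forms the allyl group after the hydrogenation step. The aryl bromide is inert under these conditions and the tertiary alcohol only consumes one equivalent of the reagent.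

Step 13
Reactants: 22 2-allyl-4-bromophenol
Product: 23 2-allyl-4-(4,4,5,5-tetramethyl-1,3,2-dioxaborolan-2-yl)phenol
Conditions: B2pin2, PdCl2(dppf) (3 mol %), KOAc, 1,4-dioxane, 85 °C
Reagents that add atoms: bis(pinacolato)diboron, CC1(C)OB(OC1(C)C)B1OC(C)(C)C(C)(C)O1
Why: Miyaura borylation of the aryl bromide. KOAc is too weak a base to couple the product further or to move the allyl double bond, and the free phenol is tolerated.

Step 14
Reactants: 21 2-[(2R,4aS,7R,8aS)-2-(4-allyl-2-bromophenoxy)-2,4a-dimethyldecahydronaphthalen-7-yl]propan-2-ol; 23 2-allyl-4-(4,4,5,5-tetramethyl-1,3,2-dioxaborolan-2-yl)phenol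
Product: 24 3′,5-diallyl-2-{[(2R,4aS,7R,8aS)-7-(2-hydroxypropan-2-yl)-2,4a-dimethyldecahydronaphthalen-2-yl]oxy}-[1,1′-biphenyl]-4′-ol (target)
Conditions: Pd(OAc)2 (5 mol %), SPhos (10 mol %), K3PO4, PhMe/H2O 10:1, 70 °C
Reagents that add atoms: none
Why: Suzuki–Miyaura coupling with an electron-rich biaryl phosphine, which allows oxidative addition at the hindered ortho-alkoxy bromide at moderate temperature. It forms the a1–b1 bond and delivers the target with both allyl groups, the free phenol and all four stereocentres unchanged.

## Compound list

1 | hex-5-yn-2-one | CC(=O)CCC#C | starting material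
2 | allyldiisopropoxyborane | C=CCB(OC(C)C)OC(C)C | starting material
3 | diisopropyl (R)-4-methyloct-1-en-7-yn-4-yl borate | C=CC[C@](C)(OB(OC(C)C)OC(C)C)CCC#C | intermediate (not isolated)
4 | (R)-4-methyloct-1-en-7-yn-4-ol | C=CC[C@](C)(O)CCC#C | intermediate
5 | [(1E,5R)-5-(dimethylalumanyloxy)-2,5-dimethylocta-1,7-dien-1-yl]dimethylalumane | C=CC[C@](C)(O[Al](C)C)CC/C(C)=C/[Al](C)C | intermediate (not isolated)
6 | (4R,7E)-8-iodo-4,7-dimethylocta-1,7-dien-4-ol | C=CC[C@](C)(O)CC/C(C)=C/I | intermediate
7 | 3-bromo-4-fluorobenzaldehyde | O=Cc1ccc(F)c(Br)c1 | starting material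
8 | potassium (4R,7E)-8-iodo-4,7-dimethylocta-1,7-dien-4-olate | C=CC[C@](C)([O-])CC/C(C)=C/I.[K+] | intermediate (not isolated)
9 | 3-bromo-4-{[(4R,7E)-8-iodo-4,7-dimethylocta-1,7-dien-4-yl]oxy}benzaldehyde | C=CC[C@](C)(Oc1ccc(C=O)cc1Br)CC/C(C)=C/I | intermediate
10 | (3-bromo-4-{[(4R,7E)-8-iodo-4,7-dimethylocta-1,7-dien-4-yl]oxy}phenyl)methanol | C=CC[C@](C)(Oc1ccc(CO)cc1Br)CC/C(C)=C/I | intermediate
11 | 3-bromo-4-{[(4R,7E)-8-iodo-4,7-dimethylocta-1,7-dien-4-yl]oxy}benzyl pivalate | C=CC[C@](C)(Oc1ccc(COC(=O)C(C)(C)C)cc1Br)CC/C(C)=C/I | intermediate
12 | ethyl acrylate | C=CC(=O)OCC | starting material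
13 | ethyl (2E,4E,8R)-8-{2-bromo-4-[(pivaloyloxy)methyl]phenoxy}-5,8-dimethylundeca-2,4,10-trienoate | C=CC[C@](C)(Oc1ccc(COC(=O)C(C)(C)C)cc1Br)CC/C(C)=C/C=C/C(=O)OCC | intermediate
14 | ethyl (2R,4aS,7R,8aS)-2-{2-bromo-4-[(pivaloyloxy)methyl]phenoxy}-2,4a-dimethyl-1,2,3,4,4a,7,8,8a-octahydronaphthalene-7-carboxylate (ester axial) | Brc1cc(COC(=O)C(C)(C)C)ccc1O[C@]2(C)CC[C@]3(C)C=C[C@H](C(=O)OCC)C[C@H]3C2 | intermediate
15 | ethyl (2R,4aS,7S,8aS)-2-{2-bromo-4-[(pivaloyloxy)methyl]phenoxy}-2,4a-dimethyldecahydronaphthalene-7-carboxylate (ester axial) | Brc1cc(COC(=O)C(C)(C)C)ccc1O[C@]2(C)CC[C@]3(C)CC[C@H](C(=O)OCC)C[C@H]3C2 | intermediate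
16 | ethyl (2R,4aS,7S,8aS)-2-[2-bromo-4-(hydroxymethyl)phenoxy]-2,4a-dimethyldecahydronaphthalene-7-carboxylate (ester axial) | Brc1cc(CO)ccc1O[C@]2(C)CC[C@]3(C)CC[C@H](C(=O)OCC)C[C@H]3C2 | intermediate (not isolated)
17 | ethyl (2R,4aS,7R,8aS)-2-[2-bromo-4-(hydroxymethyl)phenoxy]-2,4a-dimethyldecahydronaphthalene-7-carboxylate (ester equatorial) | Brc1cc(CO)ccc1O[C@]2(C)CC[C@]3(C)CC[C@@H](C(=O)OCC)C[C@H]3C2 | intermediate
18 | 1-[(2R,4aS,7R,8aS)-2-[2-bromo-4-(hydroxymethyl)phenoxy]-2,4a-dimethyldecahydronaphthalen-7-yl]ethan-1-one | Brc1cc(CO)ccc1O[C@]2(C)CC[C@]3(C)CC[C@@H](C(C)=O)C[C@H]3C2 | intermediate (not isolated)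
19 | 2-[(2R,4aS,7R,8aS)-2-[2-bromo-4-(hydroxymethyl)phenoxy]-2,4a-dimethyldecahydronaphthalen-7-yl]propan-2-ol | Brc1cc(CO)ccc1O[C@]2(C)CC[C@]3(C)CC[C@@H](C(C)(C)O)C[C@H]3C2 | intermediate
20 | 2-[(2R,4aS,7R,8aS)-2-[2-bromo-4-(bromomethyl)phenoxy]-2,4a-dimethyldecahydronaphthalen-7-yl]propan-2-ol | Brc1cc(CBr)ccc1O[C@]2(C)CC[C@]3(C)CC[C@@H](C(C)(C)O)C[C@H]3C2 | intermediate
21 | 2-[(2R,4aS,7R,8aS)-2-(4-allyl-2-bromophenoxy)-2,4a-dimethyldecahydronaphthalen-7-yl]propan-2-ol | C=CCc1ccc(O[C@]2(C)CC[C@]3(C)CC[C@@H](C(C)(C)O)C[C@H]3C2)c(Br)c1 | intermediate
22 | 2-allyl-4-bromophenol | C=CCc1cc(Br)ccc1O | starting material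
23 | 2-allyl-4-(4,4,5,5-tetramethyl-1,3,2-dioxaborolan-2-yl)phenol | C=CCc1cc(B2OC(C)(C)C(C)(C)O2)ccc1O | intermediate
24 | 3′,5-diallyl-2-{[(2R,4aS,7R,8aS)-7-(2-hydroxypropan-2-yl)-2,4a-dimethyldecahydronaphthalen-2-yl]oxy}-[1,1′-biphenyl]-4′-ol | C=CCc1ccc(O[C@]2(C)CC[C@]3(C)CC[C@@H](C(C)(C)O)C[C@H]3C2)c(-c2ccc(O)c(CC=C)c2)c1 | target

## Step count and least certain steps

Total: 14 steps. Longest linear sequence: 13 steps (steps 1 to 12, then step 14); step 13 is the only side-branch step.

**Step 7 (key step).** Two things are most likely to go wrong. The first is incomplete diastereocontrol: ring fusion and facial selectivity both rest on small conformational energy differences at about 200 °C. The second is loss of substrate by competing thermal processes before the slow cycloaddition of an unactivated alkene to a diene with an inside methyl group takes place. These are a 1,5-hydrogen shift from the inside methyl into the diene and elimination of the phenol from the tertiary ether if any acid is formed.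

Fallback: the decalin is made without a cycloaddition, by Robinson annulation from the chiral pool, and the aryl ether is attached afterwards. Of the compounds of the route it uses only 7, from which it sets out, and it returns at 19. (+)-Dihydrocarvone F1 is condensed with (R)-1-phenylethylamine to the imine F2. Its enamine tautomer adds to but-3-en-2-one on the face chosen by the auxiliary (trans to the isopropenyl group), and hydrolysis gives the diketone F3. NaOMe closes F3 to the octalenone F4, with the 4a-methyl cis to the isopropenyl group. Li in liquid NH3 reduces F4 to the trans-fused decalinone F5. MeTi(OiPr)3 adds from the equatorial side to give the axial tertiary alcohol F6. Its potassium alkoxide and 7 give the aldehyde F7 by SNAr. NaBH4 gives the benzylic alcohol F8. Mukaiyama hydration of the isopropenyl group (Co(acac)2, PhSiH3, O2) gives 19.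

**Step 1.** Most likely to go wrong is insufficient enantioselectivity, because the catalyst must tell a methyl group from an unbranched alkyl chain.

Fallback: the stereocentre is bought and two epoxide openings attach the two chains. It uses neither 1 nor 2; it sets out from commercial (R)-2-methylglycidol F9 and returns at 4. Vinylmagnesium bromide with CuI opens F9 at its CH2 terminus to the diol F10. Tosyl chloride in pyridine sulfonylates only the primary hydroxyl to give the monotosylate F11. NaH closes the new epoxide F12 without touching the C–O bond of the stereocentre. Propargylmagnesium bromide opens F12 at CH2 to give 4.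

**Step 3.** Most likely to go wrong is consumption of the aldehyde by alkoxide-induced hydride transfer (disproportionation of the Cannizzaro or Tishchenko kind) while the hindered tertiary alkoxide substitutes slowly.

Fallback: a nitrile replaces the aldehyde as activating group, so that no carbonyl group meets the alkoxide. It sets out from 6 (through 8) and returns at 9. 8 and 3-bromo-4-fluorobenzonitrile F13 give the nitrile F14 by SNAr. i-Bu2AlH (one equivalent, −78 °C, then aqueous potassium sodium tartrate) reduces F14 to 9.

**Step 9.** Most likely to go wrong is incomplete epimerisation, because the equatorial preference of an ester group is only about one kcal/mol, so that part of the material stays axial at equilibrium and must be recycled.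

Fallback: C7 is set by face-selective hydrogenation in place of equilibration. It sets out from 14 and returns at 17. DBU moves the ring double bond of 14 into conjugation to give the α,β-unsaturated ester F15 (C6=C7). Hydrogenation with [Ir(cod)(py)(PCy3)]PF6, which tolerates the aryl bromide, should deliver hydrogen to the face opposite the axial angular methyl and give the equatorial ester pivalate F16. Ethanolysis of the pivalate (K2CO3, EtOH) gives 17.

**Step 14.** Most likely to go wrong is slow oxidative addition at the hindered, electron-rich bromide. This leaves time for protodeboronation of 23 and for migration of the allyl double bonds into conjugation through palladium hydride species.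

Fallback: the biaryl is formed before any allyl group exists and the synthesis ends with a Claisen rearrangement. It sets out from 19 and returns at 24. Suzuki–Miyaura coupling of 19 with 4-hydroxyphenylboronic acid F17 gives the biaryl triol F18. Allyl bromide and K2CO3 alkylate only the phenol to give the allyl ether F19. Appel bromination gives the benzylic bromide F20. Vinylmagnesium bromide with CuI gives the allyl arene F21. Thermal aromatic Claisen rearrangement (N,N-diethylaniline, about 190 °C) moves the O-allyl group to the ortho carbon and gives 24.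

## Further compounds

F1 | step 7 | (2R,5R)-2-methyl-5-(prop-1-en-2-yl)cyclohexan-1-one, (+)-dihydrocarvone | C[C@@H]1CC[C@@H](C(C)=C)CC1=O
F2 | step 7 | (5R)-2-methyl-N-[(1R)-1-phenylethyl]-5-(prop-1-en-2-yl)cyclohexan-1-imine (C2 epimers) | CC1CC[C@@H](C(C)=C)CC1=N[C@H](C)c2ccccc2
F3 | step 7 | (2S,5R)-2-methyl-2-(3-oxobutyl)-5-(prop-1-en-2-yl)cyclohexan-1-one | CC(=O)CC[C@]1(C)CC[C@@H](C(C)=C)CC1=O
F4 | step 7 | (4aS,7R)-4a-methyl-7-(prop-1-en-2-yl)-4,4a,5,6,7,8-hexahydronaphthalen-2(3H)-one | O=C1CC[C@]2(C)CC[C@@H](C(C)=C)CC2=C1
F5 | step 7 | (4aS,7R,8aS)-4a-methyl-7-(prop-1-en-2-yl)octahydronaphthalen-2(1H)-one | O=C1CC[C@]2(C)CC[C@@H](C(C)=C)C[C@H]2C1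
F6 | step 7 | (2R,4aS,7R,8aS)-2,4a-dimethyl-7-(prop-1-en-2-yl)decahydronaphthalen-2-ol | O[C@]1(C)CC[C@]2(C)CC[C@@H](C(C)=C)C[C@H]2C1
F7 | step 7 | 3-bromo-4-{[(2R,4aS,7R,8aS)-2,4a-dimethyl-7-(prop-1-en-2-yl)decahydronaphthalen-2-yl]oxy}benzaldehyde | O=Cc1ccc(O[C@]2(C)CC[C@]3(C)CC[C@@H](C(C)=C)C[C@H]3C2)c(Br)c1
F8 | step 7 | (3-bromo-4-{[(2R,4aS,7R,8aS)-2,4a-dimethyl-7-(prop-1-en-2-yl)decahydronaphthalen-2-yl]oxy}phenyl)methanol | OCc1ccc(O[C@]2(C)CC[C@]3(C)CC[C@@H](C(C)=C)C[C@H]3C2)c(Br)c1
F9 | step 1 | (R)-(2-methyloxiran-2-yl)methanol | C[C@@]1(CO)CO1
F10 | step 1 | (S)-2-methylpent-4-ene-1,2-diol | C[C@@](O)(CO)CC=C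
F11 | step 1 | (S)-2-hydroxy-2-methylpent-4-en-1-yl 4-methylbenzenesulfonate | C[C@@](O)(COS(=O)(=O)c1ccc(C)cc1)CC=C
F12 | step 1 | (S)-2-allyl-2-methyloxirane | C[C@]1(CC=C)CO1
F13 | step 3 | 3-bromo-4-fluorobenzonitrile | N#Cc1ccc(F)c(Br)c1
F14 | step 3 | 3-bromo-4-{[(4R,7E)-8-iodo-4,7-dimethylocta-1,7-dien-4-yl]oxy}benzonitrile | C=CC[C@](C)(Oc1ccc(C#N)cc1Br)CC/C(C)=C/I
F15 | step 9 | ethyl (2R,4aR,8aS)-2-{2-bromo-4-[(pivaloyloxy)methyl]phenoxy}-2,4a-dimethyl-1,2,3,4,4a,5,8,8a-octahydronaphthalene-7-carboxylate | Brc1cc(COC(=O)C(C)(C)C)ccc1O[C@]2(C)CC[C@]3(C)CC=C(C(=O)OCC)C[C@H]3C2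
F16 | step 9 | ethyl (2R,4aS,7R,8aS)-2-{2-bromo-4-[(pivaloyloxy)methyl]phenoxy}-2,4a-dimethyldecahydronaphthalene-7-carboxylate (ester equatorial) | Brc1cc(COC(=O)C(C)(C)C)ccc1O[C@]2(C)CC[C@]3(C)CC[C@@H](C(=O)OCC)C[C@H]3C2
F17 | step 14 | 4-hydroxyphenylboronic acid | OB(O)c1ccc(O)cc1
F18 | step 14 | 5-(hydroxymethyl)-2-{[(2R,4aS,7R,8aS)-7-(2-hydroxypropan-2-yl)-2,4a-dimethyldecahydronaphthalen-2-yl]oxy}-[1,1′-biphenyl]-4′-ol | OCc1ccc(O[C@]2(C)CC[C@]3(C)CC[C@@H](C(C)(C)O)C[C@H]3C2)c(-c2ccc(O)cc2)c1
F19 | step 14 | 2-[(2R,4aS,7R,8aS)-2-{[4′-(allyloxy)-5-(hydroxymethyl)-[1,1′-biphenyl]-2-yl]oxy}-2,4a-dimethyldecahydronaphthalen-7-yl]propan-2-ol | OCc1ccc(O[C@]2(C)CC[C@]3(C)CC[C@@H](C(C)(C)O)C[C@H]3C2)c(-c2ccc(OCC=C)cc2)c1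
F20 | step 14 | 2-[(2R,4aS,7R,8aS)-2-{[4′-(allyloxy)-5-(bromomethyl)-[1,1′-biphenyl]-2-yl]oxy}-2,4a-dimethyldecahydronaphthalen-7-yl]propan-2-ol | BrCc1ccc(O[C@]2(C)CC[C@]3(C)CC[C@@H](C(C)(C)O)C[C@H]3C2)c(-c2ccc(OCC=C)cc2)c1
F21 | step 14 | 2-[(2R,4aS,7R,8aS)-2-{[5-allyl-4′-(allyloxy)-[1,1′-biphenyl]-2-yl]oxy}-2,4a-dimethyldecahydronaphthalen-7-yl]propan-2-ol | C=CCc1ccc(O[C@]2(C)CC[C@]3(C)CC[C@@H](C(C)(C)O)C[C@H]3C2)c(-c2ccc(OCC=C)cc2)c1
A1 | alternative 1 | 2-methoxy-5-methylcyclohexa-2,5-diene-1,4-dione | COC1=CC(=O)C(C)=CC1=O
A2 | alternative 1 | triisopropyl[(2-methylidenebut-3-en-1-yl)oxy]silane | C=CC(=C)CO[Si](C(C)C)(C(C)C)C(C)C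
A3 | alternative 1 | (4aR,8aS)-2-methoxy-4a-methyl-7-{[(triisopropylsilyl)oxy]methyl}-4a,5,8,8a-tetrahydronaphthalene-1,4-dione (cis-fused) | COC1=CC(=O)[C@]2(C)CC=C(CO[Si](C(C)C)(C(C)C)C(C)C)C[C@@H]2C1=O
A4 | alternative 2 | tert-butyl{4-[3-{[(2R,4aS,7R,8aS)-2,4a-dimethyl-7-(prop-1-en-2-yl)decahydronaphthalen-2-yl]oxy}buta-1,3-dien-2-yl]phenoxy}dimethylsilane | C=C(O[C@]1(C)CC[C@]2(C)CC[C@@H](C(C)=C)C[C@H]2C1)C(=C)c1ccc(O[Si](C)(C)C(C)(C)C)cc1
A5 | alternative 2 | methyl propiolate | C#CC(=O)OC
A6 | alternative 2 | methyl 5-{4-[(tert-butyldimethylsilyl)oxy]phenyl}-4-{[(2R,4aS,7R,8aS)-2,4a-dimethyl-7-(prop-1-en-2-yl)decahydronaphthalen-2-yl]oxy}cyclohexa-1,4-diene-1-carboxylate | COC(=O)C1=CCC(O[C@]2(C)CC[C@]3(C)CC[C@@H](C(C)=C)C[C@H]3C2)=C(c2ccc(O[Si](C)(C)C(C)(C)C)cc2)C1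
A7 | alternative 3 | 2-(5-allyl-2-{[(2R,4aS,7R,8aS)-2,4a-dimethyl-7-{2-[(triethylsilyl)oxy]propan-2-yl}decahydronaphthalen-2-yl]oxy}phenyl)acetaldehyde | O=CCc1cc(CC=C)ccc1O[C@]2(C)CC[C@]3(C)CC[C@@H](C(C)(C)O[Si](CC)(CC)CC)C[C@H]3C2
A8 | alternative 3 | hepta-1,6-dien-3-one | C=CCCC(=O)C=C
A9 | alternative 3 | 2-allyl-4-(5-allyl-2-{[(2R,4aS,7R,8aS)-2,4a-dimethyl-7-{2-[(triethylsilyl)oxy]propan-2-yl}decahydronaphthalen-2-yl]oxy}phenyl)cyclohex-2-en-1-one (both epimers at the aryl-bearing ring carbon) | O=C1CCC(c2cc(CC=C)ccc2O[C@]3(C)CC[C@]4(C)CC[C@@H](C(C)(C)O[Si](CC)(CC)CC)C[C@H]4C3)C=C1CC=C
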